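**Retrosynthetic overview**
1. The strategy rests on one feature: the ring D carboxyl (on ring D C1) and the ring A C7–OH flank the C8–C2(ring D) biaryl bond. O7 is therefore delivered by the carboxyl group itself through a six-membered lactone (O7, C=O, ring D C1, ring D C2, C8, C7) that is closed and later reopened.
2. Target ⇐ hydrolysis of that lactone ⇐ BBr3 demethylation ⇐ anodic C7–H lactonization of the 7-unsubstituted 8-aryl-5-methoxyflavone acid.
3. Acid ⇐ Pinnick oxidation ⇐ Suzuki coupling of the flavone 8-boronate with 2-bromo-3,4-dimethoxybenzaldehyde (only three ortho substituents at the axis, since C7 is still C–H).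
4. 8-Bromoflavone ⇐ 6-endo cyclization of an o-alkynoylphenol ⇐ acetylide addition to 3-bromo-2-hydroxy-6-methoxybenzaldehyde ⇐ magnesium-mediated ortho-formylation of 2-bromo-5-methoxyphenol. Formylation is chosen because Friedel–Crafts or Fries acetylation of this phenol would favour the position para to OH.
5. Ring order: ring C (pyranone) first, then the biaryl bond, then the temporary lactone ring, which is opened in the last step.

Key step: step 8

Remark: the target SMILES carries no stereodescriptor, so the C8–C2(ring D) axis is made without control; the open hydroxy acid is taken to be isolable because re-closure would restore the bay-region clash between the ring D C3–OH and O1.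

**Step 1**
Reactants: 1 2-bromo-5-methoxyphenol
Product: 3 3-bromo-2-hydroxy-6-methoxybenzaldehyde, via salicyl alcohol 2 (not isolated)
Conditions: MgCl2 (anhydrous, 2 equiv), Et3N (4 equiv), (CH2O)n (6 equiv), MeCN, reflux; then 1 M HCl
Reagents that add atoms: paraformaldehyde (formaldehyde unit), C=O
Why: Magnesium-mediated (Casnati–Skattebøl) ortho-formylation delivers formaldehyde from the magnesium phenoxide only to a carbon ortho to oxygen, and with C2 blocked by bromine the sole free ortho carbon lies between OH and OMe; the salicyl alcohol 2 is oxidized in the flask by a second formaldehyde through Oppenauer-type hydride transfer.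

**Step 2**
Reactants: 3 3-bromo-2-hydroxy-6-methoxybenzaldehyde; 4 4-ethynyl-1,2-dimethoxybenzene
Product: 5 6-bromo-2-[3-(3,4-dimethoxyphenyl)-1-hydroxyprop-2-yn-1-yl]-3-methoxyphenol (racemic)
Conditions: 4 (2.5 equiv), n-BuLi (2.4 equiv), THF, −78 °C; then 3, −78 to 0 °C; aq. NH4Cl
Reagents that add atoms: none
Why: 1,2-Addition of a lithium acetylide to the aldehyde; the first equivalent forms the lithium phenoxide, acetylides do not undergo bromine–lithium exchange, and the carbinol centre forms racemic and is removed in step 3.

**Step 3**
Reactants: 5 6-bromo-2-[3-(3,4-dimethoxyphenyl)-1-hydroxyprop-2-yn-1-yl]-3-methoxyphenol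
Product: 6 1-(3-bromo-2-hydroxy-6-methoxyphenyl)-3-(3,4-dimethoxyphenyl)prop-2-yn-1-one
Conditions: MnO2 (activated, 15 equiv), CH2Cl2, rt
Reagents that add atoms: none
Why: MnO2 oxidation of a secondary alcohol that is both benzylic and propargylic should be fast and chemoselective beside the free phenol and the aryl bromide.

**Step 4**
Reactants: 6 1-(3-bromo-2-hydroxy-6-methoxyphenyl)-3-(3,4-dimethoxyphenyl)prop-2-yn-1-one
Product: 7 8-bromo-2-(3,4-dimethoxyphenyl)-5-methoxy-4H-chromen-4-one
Conditions: TfOH (1 equiv), CH2Cl2, 0 °C to rt
Reagents that add atoms: none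
Why: Acid-promoted 6-endo-dig oxa-Michael cycloisomerization of an o-alkynoylphenol; protonation of the ynone carbonyl puts positive charge on the alkyne carbon bearing the electron-rich dimethoxyphenyl group, so the phenol oxygen closes the pyranone and not the five-membered aurone.

**Step 5**
Reactants: 7 8-bromo-2-(3,4-dimethoxyphenyl)-5-methoxy-4H-chromen-4-one
Product: 8 2-(3,4-dimethoxyphenyl)-5-methoxy-8-(4,4,5,5-tetramethyl-1,3,2-dioxaborolan-2-yl)-4H-chromen-4-one
Conditions: B2pin2 (1.5 equiv), Pd(dppf)Cl2 (5 mol%), KOAc (3 equiv), 1,4-dioxane, 90 °C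
Reagents that add atoms: bis(pinacolato)diboron, CC1(C)OB(OC1(C)C)B1OC(C)(C)C(C)(C)O1
Why: Miyaura borylation of an aryl bromide with a single ortho substituent (O1); KOAc is too weak a base to start Suzuki homocoupling, and the chromone and ethers are inert.

**Step 6**
Reactants: 8 flavone 8-pinacol boronate; 9 2-bromo-3,4-dimethoxybenzaldehyde
Product: 10 2-[2-(3,4-dimethoxyphenyl)-5-methoxy-4-oxo-4H-chromen-8-yl]-3,4-dimethoxybenzaldehyde
Conditions: Pd(OAc)2 (5 mol%), SPhos (10 mol%), K3PO4 (3 equiv), toluene/H2O (10:1), 100 °C
Reagents that add atoms: none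
Why: Suzuki–Miyaura coupling; the ortho-formyl group activates the C–Br bond for oxidative addition, the bulky electron-rich biarylphosphine SPhos is suited to tri-ortho-substituted biaryls, and the boronate carbon has only one ortho substituent because C7 is C–H.

**Step 7**
Reactants: 10 biaryl aldehyde
Product: 11 2-[2-(3,4-dimethoxyphenyl)-5-methoxy-4-oxo-4H-chromen-8-yl]-3,4-dimethoxybenzoic acid
Conditions: NaClO2 (3 equiv), NaH2PO4 (3 equiv), 2-methyl-2-butene (10 equiv), t-BuOH/THF/H2O, rt
Reagents that add atoms: sodium chlorite, [Na+].[O-]Cl=O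
Why: Pinnick oxidation converts the aryl aldehyde to the acid under buffered conditions, with 2-methyl-2-butene trapping HOCl so that the electron-rich rings are not chlorinated and the chromone is untouched.

**Step 8**
Reactants: 11 2-[2-(3,4-dimethoxyphenyl)-5-methoxy-4-oxo-4H-chromen-8-yl]-3,4-dimethoxybenzoic acid
Product: 12 pentamethyl ether lactone (O7 of ring A acylated by the ring D carboxyl; six-membered benzo[c]chromen-6-one-type ring)
Conditions: undivided cell, graphite anode, Pt cathode, n-Bu4NBF4 (0.1 M), 2,6-lutidine (1 equiv), MeCN/HFIP (9:1), constant current 5 mA cm−2, about 2.2 F mol−1, rt, stopped at partial conversion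
Reagents that add atoms: none
Why: Anodic oxidation of the carboxylate of 11 (an electron-rich 4-methoxybenzoate, expected to be oxidized before the chromone) should give an aroyloxy radical that adds to C7 of ring A, and a second electron transfer with loss of the C7 proton restores aromaticity while protons are reduced to H2 at the cathode. The closest known reaction is the electrochemical dehydrogenative lactonization of biaryl-2-carboxylic acids to benzo[c]chromen-6-ones, which also has chemical variants with K2S2O8 and AgNO3. The six-membered lactone (O7, the carboxyl carbon, ring D C1 and C2, C8, C7) closes by O–C7 bond formation onto the arene, formally a 6-endo attack on the C7–C8 bond. No stereocenter is formed, and the biaryl axis is tied into the lactone without a defined configuration. The step needs site selectivity between the two ring A positions ortho to C8, and the substrate secures it because C8a is fully substituted by O1 and only C7 carries a hydrogen within reach of the tethered oxygen. Chemoselectivity against oxidation of the two dimethoxyarene rings should be kept by the non-nucleophilic MeCN/HFIP medium, low current density and recovery of unreacted 11.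

**Step 9**
Reactants: 12 pentamethyl ether lactone
Product: 13 lactone pentaol (same lactone with free OH at C5 and C3' and C4' and ring D C3 and C4)
Conditions: BBr3 (12 equiv), CH2Cl2, −78 °C to rt; then ice–water
Reagents that add atoms: none
Why: BBr3 ether cleavage should remove all five aryl methyl ethers, the 5-OMe fastest through chelation to the C4 carbonyl, while the aryl lactone and the chromone survive as they do in demethylations of methoxylated benzo[c]chromen-6-ones.

**Step 10**
Reactants: 13 lactone pentaol
Product: 15 2-[2-(3,4-dihydroxyphenyl)-5,7-dihydroxy-4-oxo-4H-chromen-8-yl]-3,4-dihydroxybenzoic acid (target), via ring-opened disodium salt 14 (not isolated)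
Conditions: NaOH (0.5 M aq, degassed, 8 equiv), THF, argon, 0 °C to rt; then 1 M HCl, 0 °C, to pH 3; C18 chromatography (H2O/MeCN), freeze-drying
Reagents that add atoms: sodium hydroxide, [Na+].[OH-]
Why: Saponification of a phenolic lactone: hydroxide opening is helped by relief of the bay-region clash between the ring D C3–OH and O1, and cold acidification to pH 3 protonates the carboxylate without heat or strong acid that would promote re-closure.

**Compound list**
1 | 2-bromo-5-methoxyphenol | COc1ccc(Br)c(O)c1 | starting material
2 | 6-bromo-2-(hydroxymethyl)-3-methoxyphenol (salicyl alcohol, not isolated) | COc1ccc(Br)c(O)c1CO | intermediate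
3 | 3-bromo-2-hydroxy-6-methoxybenzaldehyde | COc1ccc(Br)c(O)c1C=O | intermediate
4 | 4-ethynyl-1,2-dimethoxybenzene | COc1ccc(C#C)cc1OC | starting material
5 | 6-bromo-2-[3-(3,4-dimethoxyphenyl)-1-hydroxyprop-2-yn-1-yl]-3-methoxyphenol (racemic) | COc1ccc(Br)c(O)c1C(O)C#Cc1ccc(OC)c(OC)c1 | intermediate
6 | 1-(3-bromo-2-hydroxy-6-methoxyphenyl)-3-(3,4-dimethoxyphenyl)prop-2-yn-1-one | COc1ccc(Br)c(O)c1C(=O)C#Cc1ccc(OC)c(OC)c1 | intermediate
7 | 8-bromo-2-(3,4-dimethoxyphenyl)-5-methoxy-4H-chromen-4-one | COc1ccc(cc1OC)-c1cc(=O)c2c(OC)ccc(Br)c2o1 | intermediate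
8 | 2-(3,4-dimethoxyphenyl)-5-methoxy-8-(4,4,5,5-tetramethyl-1,3,2-dioxaborolan-2-yl)-4H-chromen-4-one | COc1ccc(cc1OC)-c1cc(=O)c2c(OC)ccc(B3OC(C)(C)C(C)(C)O3)c2o1 | intermediate
9 | 2-bromo-3,4-dimethoxybenzaldehyde | COc1ccc(C=O)c(Br)c1OC | starting material
10 | 2-[2-(3,4-dimethoxyphenyl)-5-methoxy-4-oxo-4H-chromen-8-yl]-3,4-dimethoxybenzaldehyde | COc1ccc(cc1OC)-c1cc(=O)c2c(OC)ccc(-c3c(C=O)ccc(OC)c3OC)c2o1 | intermediate
11 | 2-[2-(3,4-dimethoxyphenyl)-5-methoxy-4-oxo-4H-chromen-8-yl]-3,4-dimethoxybenzoic acid (key-step precursor) | COc1ccc(cc1OC)-c1cc(=O)c2c(OC)ccc(-c3c(C(=O)O)ccc(OC)c3OC)c2o1 | intermediate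
12 | pentamethyl ether lactone: compound 11 with the ring D carboxyl closed onto C7 through oxygen (key-step product) | COc1ccc(cc1OC)-c1cc(=O)c2c(OC)cc3oc(=O)c4ccc(OC)c(OC)c4c3c2o1 | intermediate
13 | lactone pentaol: compound 12 with all five methyl ethers cleaved | Oc1ccc(cc1O)-c1cc(=O)c2c(O)cc3oc(=O)c4ccc(O)c(O)c4c3c2o1 | intermediate
14 | ring-opened disodium salt (carboxylate and C7 phenoxide, not isolated) | [Na+].[Na+].[O-]C(=O)c1ccc(O)c(O)c1-c1c([O-])cc(O)c2c(=O)cc(-c3ccc(O)c(O)c3)oc12 | intermediate
15 | 2-[2-(3,4-dihydroxyphenyl)-5,7-dihydroxy-4-oxo-4H-chromen-8-yl]-3,4-dihydroxybenzoic acid | O=C(O)c1ccc(O)c(O)c1-c1c(O)cc(O)c2c(=O)cc(-c3ccc(O)c(O)c3)oc12 | target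

**Step count and risks**
Total steps: 10. Longest linear sequence: 10 steps (1 to 15); 4 and 9 are purchased and enter at steps 2 and 6.

Steps most likely to fail:

1. Step 8. The anode may oxidize the two dimethoxyarene rings instead of the carboxylate, the aroyloxy radical may lose CO2, or its addition to the electron-poor C7 (para to the C4 carbonyl) may be too slow. The fallback sets out from 11 and replaces radical attack by inner-sphere C–H activation: Pd(OAc)2 (10 mol%), N-acetylglycine, KOAc and PhI(OAc)2 in t-BuOH at 80–100 °C. The carboxylate directs divalent palladium to C7–H through a seven-membered palladacycle, oxidation to tetravalent palladium follows, and C–O reductive elimination should give 12, where the route is rejoined. This known palladium-catalyzed lactonization of 2-arylbenzoic acids makes no new compound (F0).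

2. Step 10. The lactone may re-close during acidification and concentration, and the catecholate rings may be oxidized by air in base. The fallback sets out from 13 and avoids aqueous acid altogether. The lactone is opened with degassed aqueous NaOH as before, water is removed, and the residue is alkylated with BnBr and K2CO3 in DMF at rt to give benzyl 3,4-bis(benzyloxy)-2-[7-(benzyloxy)-2-[3,4-bis(benzyloxy)phenyl]-5-hydroxy-4-oxo-4H-chromen-8-yl]benzoate F1, in which the chelated 5-OH stays free. Hydrogenolysis (H2, 1 atm, Pd/C, THF/MeOH, rt) should then remove the six benzyl groups under neutral conditions and return to the route at 15.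

3. Step 6. Protodeboronation of the flavone boronate may outrun transmetalation onto the hindered arylpalladium bromide, and the aldehyde may suffer under hot aqueous base. The fallback sets out from 7 and uses a base-free Stille coupling instead. Compound 7 with Bu3SnSnBu3 and Pd(PPh3)4 in toluene at 110 °C should give 2-(3,4-dimethoxyphenyl)-5-methoxy-8-(tributylstannyl)-4H-chromen-4-one F2. F2 is then coupled with 9 using Pd(PPh3)4, CuI and CsF in DMF at 60 °C, which returns to the route at 10.

**Further compounds**
F0 | step 8 | none | none
F1 | step 10 | benzyl 3,4-bis(benzyloxy)-2-[7-(benzyloxy)-2-[3,4-bis(benzyloxy)phenyl]-5-hydroxy-4-oxo-4H-chromen-8-yl]benzoate | O=C(OCc1ccccc1)c1ccc(OCc2ccccc2)c(OCc2ccccc2)c1-c1c(OCc2ccccc2)cc(O)c2c(=O)cc(-c3ccc(OCc4ccccc4)c(OCc4ccccc4)c3)oc12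
F2 | step 6 | 2-(3,4-dimethoxyphenyl)-5-methoxy-8-(tributylstannyl)-4H-chromen-4-one | CCCC[Sn](CCCC)(CCCC)c1ccc(OC)c2c(=O)cc(-c3ccc(OC)c(OC)c3)oc12
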